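**Retrosynthetic overview** (isochroman numbering C1–C8a for both halves)

1. The C7–CH(CH3) bond is cut as a Michael addition: C7 of the quinone methide decarboxycitrinin 20 adds to an ortho-quinone methide 21 released from benzylic alcohol 16, with a chiral phosphoric acid setting the linker centre.
2. Both partners come from one lactone, 13: C7 formylation and MeMgBr addition give 16; silylation, DIBAL-H reduction and desilylation–dehydration give 20.
3. Lactone 13 comes from aryl bromide 9 by Br/Li exchange, carboxylation, lactonisation and demethylation.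
4. Bromide 9 comes from (2R,3S)-3-arylbutan-2-ol 8: aryl Grignard 5 opens (2S,3S)-2,3-epoxybutane (sets C4), then Mitsunobu inversion sets C3.
5. Ring order: arene (bought) → δ-lactone (step 7) → quinone methide pyran of the left half (step 13) → union (step 14, no ring formed).

Assumption: (2S,3S)-2,3-epoxybutane is bought as such, and the TRIP enantiomer that gives the (R)-linker is chosen by checking the sense of induction on the first run.

**Step 1**
Reactants: 1 1-bromo-3,5-dimethoxybenzene
Product: 2 2-bromo-4,6-dimethoxybenzaldehyde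
Conditions: POCl3, DMF, 0 → 90 °C; then ice/H2O
Reagents that add atoms: N,N-dimethylformamide, CN(C)C=O
Why: Vilsmeier–Haack formylation goes to the position para to one methoxy and ortho to the other (C2 and C6 are equivalent) in preference to the site between the two methoxy groups.

**Step 2**
Reactants: 2 2-bromo-4,6-dimethoxybenzaldehyde
Product: 3 1-bromo-3,5-dimethoxy-2-methylbenzene
Conditions: Et3SiH (3 equiv), TFA, CH2Cl2, 0 °C → rt
Reagents that add atoms: none
Why: Ionic hydrogenation (Kursanov–Parnes reduction) of the protonated electron-rich aldehyde by two hydride transfers from the silane gives the methyl group and leaves the aryl bromide and ethers alone.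

**Step 3**
Reactants: 3 1-bromo-3,5-dimethoxy-2-methylbenzene + 4 (2S,3S)-2,3-epoxybutane
Product: 6 (2S,3S)-3-(3,5-dimethoxy-2-methylphenyl)butan-2-ol, via arylmagnesium bromide 5 (not isolated)
Conditions: Mg, THF, reflux; then CuI (10 mol%), 4, −30 → 0 °C; aqueous work-up
Reagents that add atoms: none
Why: Copper-catalysed Grignard opening of the C2-symmetric epoxide is an SN2 attack with inversion at one of the two equivalent carbons while the carbinol carbon is untouched, which gives the (2S,3S) alcohol and fixes the later C4 as S.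

**Step 4**
Reactants: 6 (2S,3S)-3-(3,5-dimethoxy-2-methylphenyl)butan-2-ol
Product: 7 (2R,3S)-3-(3,5-dimethoxy-2-methylphenyl)butan-2-yl 4-nitrobenzoate
Conditions: 4-O2NC6H4CO2H, PPh3, DIAD, toluene, 0 °C → rt
Reagents that add atoms: 4-nitrobenzoic acid, OC(=O)c1ccc(cc1)[N+](=O)[O-]
Why: In the Mitsunobu reaction the carboxylate displaces the activated hydroxyl in an SN2 step, so the carbinol centre is inverted from S to R (the later C3) and the aryl-bearing centre is not touched.

**Step 5**
Reactants: 7 (2R,3S)-3-(3,5-dimethoxy-2-methylphenyl)butan-2-yl 4-nitrobenzoate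
Product: 8 (2R,3S)-3-(3,5-dimethoxy-2-methylphenyl)butan-2-ol
Conditions: K2CO3 (0.2 equiv), MeOH, rt
Reagents that add atoms: none
Why: Base-catalysed transesterification of the activated 4-nitrobenzoate frees the alcohol by acyl–oxygen cleavage, so neither stereocentre changes.

**Step 6**
Reactants: 8 (2R,3S)-3-(3,5-dimethoxy-2-methylphenyl)butan-2-ol
Product: 9 (2R,3S)-3-(2-bromo-3,5-dimethoxy-6-methylphenyl)butan-2-ol
Conditions: NBS (1.05 equiv), MeCN, 0 °C
Reagents that add atoms: N-bromosuccinimide, O=C1CCC(=O)N1Br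
Why: Electrophilic aromatic bromination with NBS takes the position para to one methoxy and ortho to the other (next to the side chain) in preference to the shielded site between the two methoxy groups, as with other 5-alkylresorcinol dimethyl ethers.

**Step 7**
Reactants: 9 (2R,3S)-3-(2-bromo-3,5-dimethoxy-6-methylphenyl)butan-2-ol
Product: 12 (3R,4S)-6,8-dimethoxy-3,4,5-trimethylisochroman-1-one, via dilithio species 10 (not isolated), via hydroxy acid 11 (not isolated)
Conditions: n-BuLi (2.2 equiv), THF, −78 °C; CO2, −78 °C → rt; aq. HCl; then TsOH (cat.), toluene, 80 °C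
Reagents that add atoms: carbon dioxide, O=C=O
Why: Bromine–lithium exchange on the lithium alkoxide, carboxylation of the aryllithium and acid-catalysed lactonisation by acyl substitution close the δ-lactone with retention at both stereocentres.

**Step 8**
Reactants: 12 (3R,4S)-6,8-dimethoxy-3,4,5-trimethylisochroman-1-one
Product: 13 (3R,4S)-6,8-dihydroxy-3,4,5-trimethylisochroman-1-one
Conditions: BBr3 (4 equiv), CH2Cl2, −78 → 0 °C; H2O
Reagents that add atoms: none
Why: Lewis-acid ether cleavage with BBr3 removes both aryl methyl ethers (the peri one helped by chelation to the lactone carbonyl) and leaves the lactone and its secondary alkyl C–O bond intact.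

**Step 9**
Reactants: 13 (3R,4S)-6,8-dihydroxy-3,4,5-trimethylisochroman-1-one
Product: 15 (3R,4S)-6,8-dihydroxy-3,4,5-trimethyl-1-oxoisochromane-7-carbaldehyde, via hydroxymethyl phenol 14 (not isolated)
Conditions: MgCl2, Et3N, (CH2O)n, MeCN, reflux; then 1 M HCl
Reagents that add atoms: formaldehyde (as paraformaldehyde), C=O
Why: In the Casnati–Skattebøl ortho-formylation the magnesium phenoxide directs formaldehyde to C7, the only free ring position, and a second formaldehyde oxidises the hydroxymethyl phenol to the aldehyde by hydride transfer.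

**Step 10**
Reactants: 15 (3R,4S)-6,8-dihydroxy-3,4,5-trimethyl-1-oxoisochromane-7-carbaldehyde
Product: 16 (3R,4S)-6,8-dihydroxy-7-(1-hydroxyethyl)-3,4,5-trimethylisochroman-1-one (both carbinol epimers; used crude)
Conditions: MeMgBr (4 equiv), THF, −78 → −20 °C; buffered aqueous quench (pH 6)
Reagents that add atoms: methylmagnesium bromide, C[Mg]Br
Why: Grignard addition occurs at the magnesium-chelated aldehyde, which is far more electrophilic than the phenoxide-deactivated lactone, and the new carbinol centre forms as a mixture that is erased in step 14.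

**Step 11**
Reactants: 13 (3R,4S)-6,8-dihydroxy-3,4,5-trimethylisochroman-1-one
Product: 17 (3R,4S)-6,8-bis[(tert-butyldimethylsilyl)oxy]-3,4,5-trimethylisochroman-1-one
Conditions: TBSOTf (2.5 equiv), 2,6-lutidine, CH2Cl2, 0 °C → rt
Reagents that add atoms: tert-butyldimethylsilyl trifluoromethanesulfonate, CC(C)(C)[Si](C)(C)OS(=O)(=O)C(F)(F)F
Why: Silyl ether formation with the reactive triflate protects both phenols, including the hydrogen-bonded peri one, so that the lactone can be reduced cleanly.

**Step 12**
Reactants: 17 (3R,4S)-6,8-bis[(tert-butyldimethylsilyl)oxy]-3,4,5-trimethylisochroman-1-one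
Product: 18 (3R,4S)-6,8-bis[(tert-butyldimethylsilyl)oxy]-3,4,5-trimethylisochroman-1-ol (both anomers)
Conditions: DIBAL-H (1.3 equiv), CH2Cl2, −78 °C; Rochelle salt
Reagents that add atoms: none
Why: DIBAL-H partial reduction stops at the lactol because the aluminium hemiacetal is stable at −78 °C, and C3 and C4 are not involved.

**Step 13**
Reactants: 18 (3R,4S)-6,8-bis[(tert-butyldimethylsilyl)oxy]-3,4,5-trimethylisochroman-1-ol
Product: 20 decarboxycitrinin [(3R,4S)-6-hydroxy-3,4,5-trimethyl-3,4-dihydro-8H-isochromen-8-one], via lactol triol 19 (not isolated)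
Conditions: TBAF, AcOH, THF, 0 °C; then toluene azeotrope (−H2O)
Reagents that add atoms: none
Why: Fluoride desilylation frees the two phenols and the lactol then loses water to the vinylogous-acid quinone methide, the same cyclisation–dehydration that ends citrinin syntheses.

**Step 14**
Reactants: 16 (3R,4S)-6,8-dihydroxy-7-(1-hydroxyethyl)-3,4,5-trimethylisochroman-1-one + 20 decarboxycitrinin
Product: 22 dicitrinone H, via ortho-quinone methide 21 (not isolated)
Conditions: 20 (1.5 equiv), TRIP (10 mol%, enantiomer selected for the (R)-linker), 4 Å MS, CHCl3, 0 °C → rt; reverse-phase HPLC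
Reagents that add atoms: none
Why: In this Brønsted-acid-catalysed Michael addition the chiral phosphoric acid dehydrates 16 to the ortho-quinone methide and holds it and the enol of 20 (C7 is its only free nucleophilic carbon) in a hydrogen-bonded complex, so C7 adds to one face of the ethylidene carbon and the (R)-linker centre is set under catalyst control before tautomerisation restores the resorcinol ring.

**Compound list**

1 | 1-bromo-3,5-dimethoxybenzene | COc1cc(Br)cc(OC)c1 | starting material
2 | 2-bromo-4,6-dimethoxybenzaldehyde | COc1cc(OC)c(C=O)c(Br)c1 | intermediate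
3 | 1-bromo-3,5-dimethoxy-2-methylbenzene | COc1cc(OC)c(C)c(Br)c1 | intermediate
4 | (2S,3S)-2,3-epoxybutane [(2S,3S)-2,3-dimethyloxirane] | C[C@@H]1O[C@H]1C | starting material
5 | (3,5-dimethoxy-2-methylphenyl)magnesium bromide | COc1cc(OC)c(C)c([Mg]Br)c1 | intermediate (not isolated)
6 | (2S,3S)-3-(3,5-dimethoxy-2-methylphenyl)butan-2-ol | C[C@H](O)[C@@H](C)c1cc(OC)cc(OC)c1C | intermediate
7 | (2R,3S)-3-(3,5-dimethoxy-2-methylphenyl)butan-2-yl 4-nitrobenzoate | C[C@@H](OC(=O)c1ccc(cc1)[N+](=O)[O-])[C@@H](C)c1cc(OC)cc(OC)c1C | intermediate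
8 | (2R,3S)-3-(3,5-dimethoxy-2-methylphenyl)butan-2-ol | C[C@@H](O)[C@@H](C)c1cc(OC)cc(OC)c1C | intermediate
9 | (2R,3S)-3-(2-bromo-3,5-dimethoxy-6-methylphenyl)butan-2-ol | C[C@@H](O)[C@@H](C)c1c(Br)c(OC)cc(OC)c1C | intermediate
10 | lithium (2R,3S)-3-(2-lithio-3,5-dimethoxy-6-methylphenyl)butan-2-olate (dilithio species) | C[C@@H](O[Li])[C@@H](C)c1c([Li])c(OC)cc(OC)c1C | intermediate (not isolated)
11 | 2-[(2S,3R)-3-hydroxybutan-2-yl]-4,6-dimethoxy-3-methylbenzoic acid | C[C@@H](O)[C@@H](C)c1c(C(=O)O)c(OC)cc(OC)c1C | intermediate (not isolated)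
12 | (3R,4S)-6,8-dimethoxy-3,4,5-trimethylisochroman-1-one | COc1cc(OC)c2C(=O)O[C@H](C)[C@@H](C)c2c1C | intermediate
13 | (3R,4S)-6,8-dihydroxy-3,4,5-trimethylisochroman-1-one | Oc1cc(O)c2C(=O)O[C@H](C)[C@@H](C)c2c1C | intermediate
14 | (3R,4S)-6,8-dihydroxy-7-(hydroxymethyl)-3,4,5-trimethylisochroman-1-one | Oc1c(CO)c(O)c2C(=O)O[C@H](C)[C@@H](C)c2c1C | intermediate (not isolated)
15 | (3R,4S)-6,8-dihydroxy-3,4,5-trimethyl-1-oxoisochromane-7-carbaldehyde | Oc1c(C=O)c(O)c2C(=O)O[C@H](C)[C@@H](C)c2c1C | intermediate
16 | (3R,4S)-6,8-dihydroxy-7-(1-hydroxyethyl)-3,4,5-trimethylisochroman-1-one (both carbinol epimers) | Oc1c(C(C)O)c(O)c2C(=O)O[C@H](C)[C@@H](C)c2c1C | intermediate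
17 | (3R,4S)-6,8-bis[(tert-butyldimethylsilyl)oxy]-3,4,5-trimethylisochroman-1-one | CC(C)(C)[Si](C)(C)Oc1cc(O[Si](C)(C)C(C)(C)C)c2C(=O)O[C@H](C)[C@@H](C)c2c1C | intermediate
18 | (3R,4S)-6,8-bis[(tert-butyldimethylsilyl)oxy]-3,4,5-trimethylisochroman-1-ol (both anomers) | CC(C)(C)[Si](C)(C)Oc1cc(O[Si](C)(C)C(C)(C)C)c2C(O)O[C@H](C)[C@@H](C)c2c1C | intermediate
19 | (3R,4S)-3,4,5-trimethylisochromane-1,6,8-triol (both anomers) | Oc1cc(O)c2C(O)O[C@H](C)[C@@H](C)c2c1C | intermediate (not isolated)
20 | decarboxycitrinin, (3R,4S)-6-hydroxy-3,4,5-trimethyl-3,4-dihydro-8H-isochromen-8-one | CC1=C2C(=CO[C@H](C)[C@H]2C)C(=O)C=C1O | intermediate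
21 | (3R,4S)-7-ethylidene-8-hydroxy-3,4,5-trimethyl-3,4-dihydro-1H-isochromene-1,6(7H)-dione (ortho-quinone methide) | CC=C1C(=O)C(C)=C2[C@H](C)[C@@H](C)OC(=O)C2=C1O | intermediate (not isolated)
22 | dicitrinone H, (3R,4S)-6,8-dihydroxy-7-{(1R)-1-[(3R,4S)-6-hydroxy-3,4,5-trimethyl-8-oxo-3,4-dihydro-8H-isochromen-7-yl]ethyl}-3,4,5-trimethylisochroman-1-one | CC1=C2C(=CO[C@H](C)[C@H]2C)C(=O)C([C@H](C)c2c(O)c(C)c3c(c2O)C(=O)O[C@H](C)[C@H]3C)=C1O | target

**Step count and risks**

Total steps: 14. Longest linear sequence: 12 (steps 1–8, 11–13, 14).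

Most likely to fail, first: step 14. Decarboxycitrinin can self-condense at its electrophilic C1, and catalyst control of a methyl-substituted ortho-quinone methide is the least precedented part. The fallback changes how the quinone methide is made and the type of catalyst. It sets out from 16: sodium 4-methylbenzenesulfinate in aqueous formic acid at rt gives the bench-stable sulfone (3R,4S)-6,8-dihydroxy-3,4,5-trimethyl-7-[1-(4-methylbenzenesulfonyl)ethyl]isochroman-1-one F1. Aqueous Na2CO3/CH2Cl2 with a quinine- or quinidine-derived bifunctional squaramide (10 mol%, of the series that gives the (R)-linker) and 20 then releases 21 by base-induced loss of sulfinate, and the enolate of 20 adds under hydrogen-bond control, so the route is rejoined at 21 and hence 22. If neither catalyst gives full control, the linker epimer (3R,4S)-6,8-dihydroxy-7-{(1S)-1-[(3R,4S)-6-hydroxy-3,4,5-trimethyl-8-oxo-3,4-dihydro-8H-isochromen-7-yl]ethyl}-3,4,5-trimethylisochroman-1-one F2 is removed by preparative HPLC.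

Second: step 10. MeMgBr may also attack the lactone, and 16 is a labile 2,6-dihydroxybenzylic alcohol. The fallback brings in the two-carbon unit as an acyl group and sets out from 13: Fries-type C-acetylation at the only free ring position (AcOH, BF3·OEt2, 80 °C; aqueous NaOAc work-up) gives (3R,4S)-7-acetyl-6,8-dihydroxy-3,4,5-trimethylisochroman-1-one F3. NaBH4 in THF/MeOH at 0 °C reduces the ketone without touching the lactone, and the route is rejoined at 16, bypassing 14 and 15.

Third: step 4. Elimination towards the styrene can compete with SN2 at this hindered, β-branched carbinol. The fallback inverts by oxidation–reduction instead of substitution and sets out from 6: Dess–Martin periodinane (NaHCO3, CH2Cl2) gives (3S)-3-(3,5-dimethoxy-2-methylphenyl)butan-2-one F4. L-Selectride in THF at −78 °C delivers hydride in the Felkin–Anh sense to give the (2R,3S) alcohol, and the route is rejoined at 8, bypassing 7.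

**Further compounds**

F1 | step 14 | (3R,4S)-6,8-dihydroxy-3,4,5-trimethyl-7-[1-(4-methylbenzenesulfonyl)ethyl]isochroman-1-one | Oc1c(C(C)S(=O)(=O)c3ccc(C)cc3)c(O)c2C(=O)O[C@H](C)[C@@H](C)c2c1C
F2 | step 14 | (3R,4S)-6,8-dihydroxy-7-{(1S)-1-[(3R,4S)-6-hydroxy-3,4,5-trimethyl-8-oxo-3,4-dihydro-8H-isochromen-7-yl]ethyl}-3,4,5-trimethylisochroman-1-one | CC1=C2C(=CO[C@H](C)[C@H]2C)C(=O)C([C@@H](C)c2c(O)c(C)c3c(c2O)C(=O)O[C@H](C)[C@H]3C)=C1O
F3 | step 10 | (3R,4S)-7-acetyl-6,8-dihydroxy-3,4,5-trimethylisochroman-1-one | Oc1c(C(C)=O)c(O)c2C(=O)O[C@H](C)[C@@H](C)c2c1C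
F4 | step 4 | (3S)-3-(3,5-dimethoxy-2-methylphenyl)butan-2-one | CC(=O)[C@@H](C)c1cc(OC)cc(OC)c1C
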